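A direct plan would join 1-(2,4-dihydroxy-6-methoxyphenyl)ethan-1-one A1 and methyl 3,5-bis(benzyloxy)-4-methoxybenzoate A2 by Claisen condensation and acid cyclodehydration to the 8-unsubstituted flavone A3, would then convert C8–H into C8–OMe to reach the 5,8-dimethoxyflavone A4, and would end with debenzylation.
Its weakest step would be the late methoxylation of C8–H, because no dependable reaction does this on a free phenol, C6 would compete and ring A would tend to over-oxidise to quinones.
The Claisen condensation would come next, because it would need a poorly soluble phenol trianion and a large excess of base and would suffer from competing O-acylation.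

Ring A carries its four oxygens O1, 8-OMe, 7-OH and 5-OMe in the same pattern as twofold-symmetric 2,5-dimethoxybenzene-1,3-diol, with C4a at either of its two equivalent C–H positions. Ring C is therefore cut across C4–C4a and O1–C2: in a thermal Mentzer annulation an aroylketene, released from a β-keto ester that holds ring B, C2, C3 and C4, acylates that C–H and the neighbouring hydroxyl closes the pyranone. One operation forms both bonds with every ring A oxygen already in place, so no C–H oxidation is needed and no phenol polyanion is acylated.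

Key step: step 7

Remark: the target has no stereocentre and no hindered axis, so no step has to set or preserve configuration.

Step 1
Reactants: 1 5-methoxybenzene-1,3-diol (5-methoxyresorcinol)
Product: 2 1-methoxy-3,5-bis(methoxymethoxy)benzene
Conditions: NaH (2.4 equiv), DMF, 0 °C; MeOCH2Cl (2.5 equiv), 0 °C → rt, 3 h
Reagents that add atoms: chloromethyl methyl ether, COCCl
Why: Williamson-type O-alkylation of both phenoxides by the hard electrophile; the two acetals are installed because they are the ortho-directing groups of step 2.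

Step 2
Reactants: 2 1-methoxy-3,5-bis(methoxymethoxy)benzene
Product: 5 4-methoxy-2,6-bis(methoxymethoxy)phenol, via aryllithium 3 (not isolated), via dimethyl arylboronate 4 (not isolated)
Conditions: n-BuLi (1.15 equiv), THF, 0 °C, 1 h; B(OMe)3 (1.5 equiv), −78 °C → rt; AcOH (1.5 equiv), 30% H2O2 (2 equiv), 0 °C → rt, 1 h
Reagents that add atoms: hydrogen peroxide, OO (gives the phenol oxygen of 5); trimethyl borate, COB(OC)OC (gives the boronate group of 4 only); n-butyllithium, [Li]CCCC (gives the lithium of 3 only)
Why: Directed ortho-metalation should occur mainly at the position flanked by both OCH2OMe groups (two chelating directors, each stronger than OMe), and borylation followed by oxidation of the C–B bond (1,2-aryl shift from boron to oxygen) turns the aryllithium into the phenol.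

Step 3
Reactants: 5 4-methoxy-2,6-bis(methoxymethoxy)phenol
Product: 6 2,5-dimethoxy-1,3-bis(methoxymethoxy)benzene
Conditions: MeI (1.5 equiv), K2CO3 (2 equiv), DMF, rt, 6 h
Reagents that add atoms: iodomethane, CI
Why: Williamson ether synthesis on the single phenoxide; the flanking acetals are stable to base.

Step 4
Reactants: 6 2,5-dimethoxy-1,3-bis(methoxymethoxy)benzene
Product: 7 2,5-dimethoxybenzene-1,3-diol
Conditions: HCl (2 M in MeOH), 45 °C, 2 h, Ar; used promptly
Reagents that add atoms: none
Why: Acid-catalysed transacetalisation to methanol frees both phenols and removes the methoxymethyl cation as volatile dimethoxymethane, while the aryl methyl ethers are inert.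

Step 5
Reactants: 8 methyl 3,5-dihydroxy-4-methoxybenzoate
Product: 9 methyl 4-methoxy-3,5-bis[(triisopropylsilyl)oxy]benzoate
Conditions: i-Pr3SiCl (2.4 equiv), imidazole (5 equiv), DMF, rt → 40 °C, 12 h
Reagents that add atoms: chlorotriisopropylsilane, CC(C)[Si](Cl)(C(C)C)C(C)C
Why: Imidazole-promoted silylation of both phenols; the bulky silyl ethers are chosen to withstand amide and enolate bases and a neutral melt and to leave with fluoride.

Step 6
Reactants: 9 methyl 4-methoxy-3,5-bis[(triisopropylsilyl)oxy]benzoate
Product: 10 ethyl 3-{4-methoxy-3,5-bis[(triisopropylsilyl)oxy]phenyl}-3-oxopropanoate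
Conditions: EtOAc (2.5 equiv), LiN(SiMe3)2 (3.2 equiv), THF, −78 °C, 30 min; then 9, −78 → 0 °C, 2 h; AcOH quench
Reagents that add atoms: ethyl acetate, CCOC(C)=O
Why: Crossed Claisen condensation of the preformed lithium enolate of ethyl acetate with a non-enolisable aryl ester; the β-keto ester is held as its enolate until the quench, which prevents a second addition.

Step 7
Reactants: 7 2,5-dimethoxybenzene-1,3-diol; 10 ethyl 3-{4-methoxy-3,5-bis[(triisopropylsilyl)oxy]phenyl}-3-oxopropanoate
Product: 13 7-hydroxy-5,8-dimethoxy-2-{4-methoxy-3,5-bis[(triisopropylsilyl)oxy]phenyl}-4H-chromen-4-one, via aroylketene 11 (not isolated), via diketone 12 (not isolated)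
Conditions: 7 (1.5 equiv), 10 (1.0 equiv), Ph2O, 240 °C, Ar sweep (EtOH and H2O distilled off), 30–45 min
Reagents that add atoms: none
Why: Mentzer pyrone synthesis (uncatalysed thermal condensation of a phenol with a β-keto ester): at 240 °C ester 10 should lose ethanol to aroylketene 11, whose O-acylation of either hydroxyl of 7 is reversible at this temperature, whereas attack through ring carbon C4 of diol 7 (ortho to one OH, para to the other, ortho to the 5-OMe) is not, so the mixture should drain to the ortho-hydroxyaryl 1,3-diketone 12. The only hydroxyl ortho to the new acyl group then adds to the aroyl carbonyl and water is lost, which closes ring C through O1–C2 by a 6-exo-trig addition followed by elimination and leaves it as an aromatic 4-pyranone; no stereocentre is formed. The step needs site selectivity on ring A and chromone-versus-coumarin selectivity: the first is settled by the symmetry of 7, whose C4 and C6 are equivalent while C2 is blocked by OMe, and the second by the absence of acid, since closure in the coumarin sense (ring carbon onto the ketone, Pechmann mode) needs protic or Lewis acid activation of the ketone. The silyl ethers keep the ring B oxygens out of the acyl-transfer equilibria, and the excess of 7 together with the lower nucleophilicity of the acylated ring A of 13 should suppress a second annulation at C6 and O7. The closest known type is the thermal condensation of phloroglucinol or resorcinol with ethyl aroylacetates to 5,7-dihydroxy- or 7-hydroxyflavones.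

Step 8
Reactants: 13 7-hydroxy-5,8-dimethoxy-2-{4-methoxy-3,5-bis[(triisopropylsilyl)oxy]phenyl}-4H-chromen-4-one
Product: 14 2-(3,5-dihydroxy-4-methoxyphenyl)-7-hydroxy-5,8-dimethoxy-4H-chromen-4-one (CNP0218554.0)
Conditions: Bu4NF (2.5 equiv), AcOH (2.5 equiv), THF, 0 °C → rt, 1 h
Reagents that add atoms: none
Why: Fluoride-mediated desilylation (strong Si–F bond) of both aryl silyl ethers, buffered by acetic acid so that the flavone and its three methyl ethers see no strong base; material that lost silicon in the melt would converge on the same product.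

**Compound list**
1 | 5-methoxybenzene-1,3-diol | COc1cc(O)cc(O)c1 | starting material
2 | 1-methoxy-3,5-bis(methoxymethoxy)benzene | COCOc1cc(OC)cc(OCOC)c1 | intermediate
3 | [4-methoxy-2,6-bis(methoxymethoxy)phenyl]lithium | [Li]c1c(OCOC)cc(OC)cc1OCOC | intermediate (not isolated)
4 | dimethyl [4-methoxy-2,6-bis(methoxymethoxy)phenyl]boronate | COCOc1cc(OC)cc(OCOC)c1B(OC)OC | intermediate (not isolated)
5 | 4-methoxy-2,6-bis(methoxymethoxy)phenol | COCOc1cc(OC)cc(OCOC)c1O | intermediate
6 | 2,5-dimethoxy-1,3-bis(methoxymethoxy)benzene | COCOc1cc(OC)cc(OCOC)c1OC | intermediate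
7 | 2,5-dimethoxybenzene-1,3-diol | COc1cc(O)c(OC)c(O)c1 | intermediate
8 | methyl 3,5-dihydroxy-4-methoxybenzoate | COC(=O)c1cc(O)c(OC)c(O)c1 | starting material
9 | methyl 4-methoxy-3,5-bis[(triisopropylsilyl)oxy]benzoate | COC(=O)c1cc(O[Si](C(C)C)(C(C)C)C(C)C)c(OC)c(O[Si](C(C)C)(C(C)C)C(C)C)c1 | intermediate
10 | ethyl 3-{4-methoxy-3,5-bis[(triisopropylsilyl)oxy]phenyl}-3-oxopropanoate | CCOC(=O)CC(=O)c1cc(O[Si](C(C)C)(C(C)C)C(C)C)c(OC)c(O[Si](C(C)C)(C(C)C)C(C)C)c1 | intermediate
11 | 3-{4-methoxy-3,5-bis[(triisopropylsilyl)oxy]phenyl}-3-oxoprop-1-en-1-one (aroylketene) | O=C=CC(=O)c1cc(O[Si](C(C)C)(C(C)C)C(C)C)c(OC)c(O[Si](C(C)C)(C(C)C)C(C)C)c1 | intermediate (not isolated)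
12 | 1-(2,4-dihydroxy-3,6-dimethoxyphenyl)-3-{4-methoxy-3,5-bis[(triisopropylsilyl)oxy]phenyl}propane-1,3-dione | COc1cc(O)c(OC)c(O)c1C(=O)CC(=O)c1cc(O[Si](C(C)C)(C(C)C)C(C)C)c(OC)c(O[Si](C(C)C)(C(C)C)C(C)C)c1 | intermediate (not isolated)
13 | 7-hydroxy-5,8-dimethoxy-2-{4-methoxy-3,5-bis[(triisopropylsilyl)oxy]phenyl}-4H-chromen-4-one | COc1cc(O)c(OC)c2oc(-c3cc(O[Si](C(C)C)(C(C)C)C(C)C)c(OC)c(O[Si](C(C)C)(C(C)C)C(C)C)c3)cc(=O)c12 | intermediate
14 | 2-(3,5-dihydroxy-4-methoxyphenyl)-7-hydroxy-5,8-dimethoxy-4H-chromen-4-one | COc1c(O)cc(-c2cc(=O)c3c(OC)cc(O)c(OC)c3o2)cc1O | target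

Total step count: 8. Longest linear sequence: 6 steps (steps 1–4, 7, 8); steps 5 and 6 form the second branch.

Steps most likely to fail

Step 7. The melt may close ring C in the coumarin sense (ring carbon onto the aroyl ketone), acylate the product a second time at C6 and O7, or lose the ketene to dimerisation. The fallback sets out from 7 and returns at 13 by the stepwise ketone route. Houben–Hoesch acylation of 7 with acetonitrile (ZnCl2, HCl gas, Et2O, 0 °C) should give, as a single regioisomer by symmetry, 1-(2,4-dihydroxy-3,6-dimethoxyphenyl)ethan-1-iminium chloride F1. Hydrolysis (H2O, 90 °C) would give 1-(2,4-dihydroxy-3,6-dimethoxyphenyl)ethan-1-one F2. Its lithium salt (LiN(SiMe3)2, 4 equiv, THF, −78 → 0 °C) would be acylated at carbon by ester 9 to diketone 12, and p-TsOH (cat.) in toluene at 80 °C should cyclodehydrate 12 to 13.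

Step 4. The methoxymethyl cation or formaldehyde set free may re-attack the very electron-rich ring to give diarylmethanes, and the free diol may oxidise in air. The fallback sets out from 6 and returns at 13; it keeps the acetals until the ring carries an acyl group. Lithiation of 6 at its only kind of ring C–H, flanked by OCH2OMe and OMe (n-BuLi, TMEDA, THF, 0 °C), would give [3,6-dimethoxy-2,4-bis(methoxymethoxy)phenyl]lithium F3. N-Methoxy-N-methylacetamide would convert it into 1-[3,6-dimethoxy-2,4-bis(methoxymethoxy)phenyl]ethan-1-one F4. Claisen condensation of its lithium enolate (LiN(SiMe3)2, THF, −78 → 0 °C) with ester 9 would give 1-[3,6-dimethoxy-2,4-bis(methoxymethoxy)phenyl]-3-{4-methoxy-3,5-bis[(triisopropylsilyl)oxy]phenyl}propane-1,3-dione F5. HCl in MeOH–THF at 40 °C should then remove both acetals from the now deactivated ring and, by way of diketone 12, close the pyranone to 13.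

Step 2. Lithiation may occur in part at a position between OCH2OMe and OMe, the doubly ortho-oxygenated arylboron intermediate may undergo protodeboronation before it is oxidised, and the electron-rich phenol may be over-oxidised by peroxide. The fallback sets out from 2 through aryllithium 3 and returns at 5; it installs the oxygen through carbon instead of boron. Quenching 3 with DMF would give 4-methoxy-2,6-bis(methoxymethoxy)benzaldehyde F6, a stable compound that can be purified from any regioisomer. Baeyer–Villiger oxidation with aryl migration (mCPBA, NaHCO3, CH2Cl2, 0 °C) would give 4-methoxy-2,6-bis(methoxymethoxy)phenyl formate F7, and methanolysis (K2CO3, MeOH, rt) would give 5.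

Further compounds
F1 | step 7 | 1-(2,4-dihydroxy-3,6-dimethoxyphenyl)ethan-1-iminium chloride | CC(=[NH2+])c1c(O)c(OC)c(O)cc1OC.[Cl-]
F2 | step 7 | 1-(2,4-dihydroxy-3,6-dimethoxyphenyl)ethan-1-one | CC(=O)c1c(O)c(OC)c(O)cc1OC
F3 | step 4 | [3,6-dimethoxy-2,4-bis(methoxymethoxy)phenyl]lithium | [Li]c1c(OCOC)c(OC)c(OCOC)cc1OC
F4 | step 4 | 1-[3,6-dimethoxy-2,4-bis(methoxymethoxy)phenyl]ethan-1-one | CC(=O)c1c(OCOC)c(OC)c(OCOC)cc1OC
F5 | step 4 | 1-[3,6-dimethoxy-2,4-bis(methoxymethoxy)phenyl]-3-{4-methoxy-3,5-bis[(triisopropylsilyl)oxy]phenyl}propane-1,3-dione | COCOc1cc(OC)c(C(=O)CC(=O)c2cc(O[Si](C(C)C)(C(C)C)C(C)C)c(OC)c(O[Si](C(C)C)(C(C)C)C(C)C)c2)c(OCOC)c1OC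
F6 | step 2 | 4-methoxy-2,6-bis(methoxymethoxy)benzaldehyde | COCOc1cc(OC)cc(OCOC)c1C=O
F7 | step 2 | 4-methoxy-2,6-bis(methoxymethoxy)phenyl formate | COCOc1cc(OC)cc(OCOC)c1OC=O
A1 | direct plan | 1-(2,4-dihydroxy-6-methoxyphenyl)ethan-1-one | CC(=O)c1c(O)cc(O)cc1OC
A2 | direct plan | methyl 3,5-bis(benzyloxy)-4-methoxybenzoate | COC(=O)c1cc(OCc2ccccc2)c(OC)c(OCc2ccccc2)c1
A3 | direct plan | 2-[3,5-bis(benzyloxy)-4-methoxyphenyl]-7-hydroxy-5-methoxy-4H-chromen-4-one | COc1cc(O)cc2oc(-c3cc(OCc4ccccc4)c(OC)c(OCc4ccccc4)c3)cc(=O)c12
A4 | direct plan | 2-[3,5-bis(benzyloxy)-4-methoxyphenyl]-7-hydroxy-5,8-dimethoxy-4H-chromen-4-one | COc1cc(O)c(OC)c2oc(-c3cc(OCc4ccccc4)c(OC)c(OCc4ccccc4)c3)cc(=O)c12
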